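The central cyclopentane (ring C) holds the enone β-carbon, the quaternary spiro carbon, the CH(4-hydroxyphenyl) carbon and the two indane ring-fusion CH carbons. The plan opens it across two bonds: spiro carbon to enone β-carbon, and CH(aryl) to the benzylic fusion CH. In one operation an indenide carbon adds to the arylidene β-carbon of a trans-diarylcyclopentanone, and the enolate formed, whose α-carbon is the future spiro centre, closes 5-exo-dig onto a pendant alkynyl Weinreb amide: a Michael/Michael [3+2] annulation. It exploits that the spiro carbon is α to the bridging ketone and the ring C sp2 carbon β to the enone carbonyl. Acylative closure of the enedione ring, convex-face 1,6-arylation and demethylation finish.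

Key step: step 8

Remark: all seven phenolic hydroxyl groups are carried as methyl ethers from catalogue building blocks and are released together in the last step.

Step 1
Reactants: 1 (S)-4-(tert-butyldimethylsilyloxy)cyclopent-2-en-1-one; 2 3,5-dimethoxyphenylmagnesium chloride
Product: 4 (S)-4-(3,5-dimethoxyphenyl)cyclopent-2-en-1-one, via trans-3-aryl-4-silyloxycyclopentanone 3 (not isolated)
Conditions: 2 (1.3 equiv), CuBr·SMe2 (10 mol%), THF, −78 to −40 °C; aq. NH4Cl; crude + DBU, CH2Cl2, 0 °C to rt
Reagents that add atoms: none
Why: Copper-catalysed conjugate addition of the aryl Grignard reagent should occur anti to the silyloxy group, and E1cB loss of silanolate from the α′ side then transposes the enone (conjugate addition/β-elimination), so the aryl-bearing stereocentre is fixed by the starting enantiomer.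

Step 2
Reactants: 4 (S)-4-(3,5-dimethoxyphenyl)cyclopent-2-en-1-one; 5 4-methoxyphenylmagnesium bromide; 6 4-methoxybenzaldehyde
Product: 8 (2R,3R,4S)-4-(3,5-dimethoxyphenyl)-2-[hydroxy(4-methoxyphenyl)methyl]-3-(4-methoxyphenyl)cyclopentan-1-one (carbinol epimers), via bromomagnesium enolate 7 (not isolated)
Conditions: 5 (1.2 equiv), CuBr·SMe2 (10 mol%), THF, −78 to −40 °C; then 6 (1.3 equiv), −78 °C; aq. NH4Cl
Reagents that add atoms: none
Why: Copper-catalysed conjugate addition anti to the C4 aryl group should set the trans-3,4-diaryl relationship and give the enolate regiospecifically at C2, where it is trapped by the aldehyde anti to the new C3 aryl group (three-component conjugate addition/aldol); the carbinol configuration is lost in the next step.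

Step 3
Reactants: 8 aldol adduct
Product: 9 (2E,3S,4S)-4-(3,5-dimethoxyphenyl)-2-(4-methoxybenzylidene)-3-(4-methoxyphenyl)cyclopentan-1-one
Conditions: p-TsOH·H2O (10 mol%), toluene, 50 °C
Reagents that add atoms: none
Why: Acid-catalysed dehydration through the 4-methoxybenzylic cation (completion of an aldol condensation) should give the thermodynamically preferred E-arylidene ketone without touching the two ring stereocentres.

Step 4
Reactants: 10 5,7-dimethoxyindan-1-one
Product: 11 2-bromo-5,7-dimethoxyindan-1-one (racemic)
Conditions: CuBr2 (2.1 equiv), EtOAc/CHCl3, reflux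
Reagents that add atoms: CuBr2, Br[Cu]Br
Why: α-Bromination of a ketone with CuBr2 proceeds through the enol and should leave the electron-rich ring unbrominated.

Step 5
Reactants: 11 2-bromo-5,7-dimethoxyindan-1-one
Product: 12 2-bromo-5,7-dimethoxyindan-1-ol (racemic, mixture of diastereomers)
Conditions: NaBH4, MeOH/THF, 0 °C
Reagents that add atoms: none
Why: Borohydride reduction of the ketone gives the bromohydrin, whose two stereocentres are removed in the next step.

Step 6
Reactants: 12 2-bromo-5,7-dimethoxyindan-1-ol
Product: 13 2-bromo-4,6-dimethoxy-1H-indene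
Conditions: p-TsOH·H2O (5 mol%), toluene, 80 °C, short reaction time
Reagents that add atoms: none
Why: Acid-catalysed E1 dehydration through a benzylic cation that the ortho and para methoxy groups stabilise should give the 2-bromoindene.

Step 7
Reactants: 13 2-bromo-4,6-dimethoxy-1H-indene; 14 N-methoxy-N-methylprop-2-ynamide
Product: 15 3-(4,6-dimethoxy-1H-inden-2-yl)-N-methoxy-N-methylprop-2-ynamide
Conditions: Pd(PPh3)2Cl2 (5 mol%), CuI (10 mol%), Et3N, THF, 50 °C, degassed
Reagents that add atoms: none
Why: Sonogashira coupling of the styrene-type vinyl bromide with the terminal alkynamide should work, and triethylamine is too weak a base to deprotonate the indene CH2 of the product.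

Step 8
Reactants: 9 (2E,3S,4S)-arylidene cyclopentanone; 15 indenyl alkynyl Weinreb amide
Product: 17 spiro [3+2] adduct (cyclopentanone of 9 spiro-fused at C2 to a new cyclopentane that is fused to the indene and carries the amide-bearing alkylidene, amide cis to the spiro carbon), via Michael-adduct cesium enolate 16 (not isolated)
Conditions: 9 (1.5 equiv), Cs2CO3 (0.3 equiv), DMSO, 20 °C; 15 added over 6 h; AcOH quench
Reagents that add atoms: none
Why: Cs2CO3 should deprotonate the indene CH2 of 15, and the indenide adds through the carbon remote from the peri methoxy group to the β-carbon of enone 9 (reversible intermolecular Michael addition, forming the CH(aryl)–CH bond) to give enolate 16; its α-carbon then attacks the β-carbon of the alkynyl amide in an irreversible 5-exo-dig Michael addition (spiro carbon to sp2 carbon bond), and in-plane protonation of the allenolate from the side of the flat indene carbon leaves the amide cis to the spiro carbon. The closest known reaction type is the base-mediated Michael/Michael (Michael-initiated ring closure) formal [3+2] annulation of a tethered donor–acceptor with an enone. One ring is closed, the spiro cyclopentane, by 5-exo-dig attack of the enolate carbon. The quaternary spiro centre should be set by attack anti to the neighbouring 4-methoxyphenyl group on C3 of the cyclopentanone; the CH(aryl) centre should place its aryl group toward the carbonyl rather than toward C3 to avoid allylic strain in the enolate; the indene CH should end trans to that aryl group because the first Michael step is reversible and this CH stays epimerisable, so the least strained ring closes. The step needs cross-addition to win over self-condensation of 15 and attack at the right indenide terminus; excess 9 with slow addition of 15 should secure the first and the peri methoxy group the second.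

Step 9
Reactants: 17 spiro [3+2] adduct
Product: 18 hexa-O-methyl dienone (bicyclo[3.2.1]oct-3-ene-2,8-dione closed, indene C=C still present, aryl group on the indene CH still missing)
Conditions: LiN(SiMe3)2 (1.1 equiv), THF, −78 to −20 °C; aq. NH4Cl at −78 °C
Reagents that add atoms: none
Why: Kinetic deprotonation of the only enolisable α-CH2 of the ketone and intramolecular Claisen-type acylation by the Weinreb amide should close the six-membered ring through a chelated tetrahedral intermediate that protects the non-enolisable β-diketone from retro-Claisen cleavage; the new bridgehead stereocentre is fixed because only the enolate face cis to the alkylidene arm can reach the amide.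

Step 10
Reactants: 18 hexa-O-methyl dienone; 5 4-methoxyphenylmagnesium bromide
Product: 20 hepta-O-methyl ether of the target, via trimethylsilyl dienol ether 19 (not isolated)
Conditions: (4-MeOC6H4)2CuMgBr [5 (2.4 equiv), CuBr·SMe2 (1.2 equiv)], Me3SiCl, THF, −78 to −30 °C; then 1 M HCl, THF, rt
Reagents that add atoms: none
Why: Organocuprate 1,6-conjugate addition to the cross-conjugated dienone should deliver the aryl group to the indene CH from the convex face, opposite the CH(aryl)–spiro bridge, and acid hydrolysis of the silyl dienol ether with protonation at the γ-carbon gives the only possible cis ring fusion and the conjugated enone.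

Step 11
Reactants: 20 hepta-O-methyl ether of the target
Product: 21 CNP0407321.1 (target)
Conditions: BBr3 (15 equiv), CH2Cl2, −78 to 0 °C; ice-water
Reagents that add atoms: none
Why: Lewis acid cleavage of the seven aryl methyl ethers (BBr3 demethylation) touches no stereocentre, and the non-enolisable diketone only has to survive a cold aqueous quench.

Compound list
1 | (S)-4-(tert-butyldimethylsilyloxy)cyclopent-2-en-1-one | O=C1C=C[C@@H](O[Si](C)(C)C(C)(C)C)C1 | starting material
2 | 3,5-dimethoxyphenylmagnesium chloride | COc1cc(OC)cc([Mg]Cl)c1 | starting material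
3 | (3R,4S)-3-(3,5-dimethoxyphenyl)-4-(tert-butyldimethylsilyloxy)cyclopentan-1-one | O=C1C[C@H](c2cc(OC)cc(OC)c2)[C@@H](O[Si](C)(C)C(C)(C)C)C1 | intermediate
4 | (S)-4-(3,5-dimethoxyphenyl)cyclopent-2-en-1-one | O=C1C[C@H](c2cc(OC)cc(OC)c2)C=C1 | intermediate
5 | 4-methoxyphenylmagnesium bromide | COc1ccc([Mg]Br)cc1 | starting material
6 | 4-methoxybenzaldehyde | COc1ccc(C=O)cc1 | starting material
7 | bromomagnesium enolate (toward C2) of trans-3-(4-methoxyphenyl)-4-(3,5-dimethoxyphenyl)cyclopentanone | Br[Mg]OC1=C[C@H](c2ccc(OC)cc2)[C@@H](c2cc(OC)cc(OC)c2)C1 | intermediate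
8 | (2R,3R,4S)-4-(3,5-dimethoxyphenyl)-2-[hydroxy(4-methoxyphenyl)methyl]-3-(4-methoxyphenyl)cyclopentan-1-one, carbinol epimers | O=C1C[C@H](c2cc(OC)cc(OC)c2)[C@@H](c2ccc(OC)cc2)[C@@H]1C(O)c1ccc(OC)cc1 | intermediate
9 | (2E,3S,4S)-4-(3,5-dimethoxyphenyl)-2-(4-methoxybenzylidene)-3-(4-methoxyphenyl)cyclopentan-1-one | O=C1C[C@H](c2cc(OC)cc(OC)c2)[C@@H](c2ccc(OC)cc2)/C1=C\c1ccc(OC)cc1 | intermediate
10 | 5,7-dimethoxyindan-1-one | O=C1CCc2cc(OC)cc(OC)c21 | starting material
11 | 2-bromo-5,7-dimethoxyindan-1-one (racemic) | O=C1C(Br)Cc2cc(OC)cc(OC)c21 | intermediate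
12 | 2-bromo-5,7-dimethoxyindan-1-ol (racemic, diastereomer mixture) | OC1C(Br)Cc2cc(OC)cc(OC)c21 | intermediate
13 | 2-bromo-4,6-dimethoxy-1H-indene | BrC1=Cc2c(OC)cc(OC)cc2C1 | intermediate
14 | N-methoxy-N-methylprop-2-ynamide | C#CC(=O)N(C)OC | starting material
15 | 3-(4,6-dimethoxy-1H-inden-2-yl)-N-methoxy-N-methylprop-2-ynamide | CON(C)C(=O)C#CC1=Cc2c(OC)cc(OC)cc2C1 | intermediate
16 | cesium enolate of the Michael adduct of the indenide of 15 with 9 (indene sp3 CH bonded to the CH(4-methoxyphenyl) carbon, alkyne still intact) | [Cs+].[O-]C1=C([C@@H](c2ccc(OC)cc2)[C@@H]2c3cc(OC)cc(OC)c3C=C2C#CC(=O)N(C)OC)[C@H](c2ccc(OC)cc2)[C@@H](c2cc(OC)cc(OC)c2)C1 | intermediate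
17 | spiro [3+2] adduct: trans-3,4-diarylcyclopentanone whose C2 is the spiro atom of an indene-fused cyclopentane carrying the CH(4-methoxyphenyl) carbon and the CH–C(=O)N(OMe)Me alkylidene (amide cis to the spiro carbon) | CON(C)C(=O)/C=C2/C3=Cc4c(OC)cc(OC)cc4[C@H]3[C@H](c3ccc(OC)cc3)[C@]23C(=O)C[C@H](c2cc(OC)cc(OC)c2)[C@H]3c2ccc(OC)cc2 | intermediate
18 | hexa-O-methyl dienone: the target skeleton with the indene C=C still in place of the two CH centres and without the aryl group on the indene CH | O=C1C=C2C3=Cc4c(OC)cc(OC)cc4[C@H]3[C@H](c3ccc(OC)cc3)[C@]23C(=O)[C@H]1[C@H](c1cc(OC)cc(OC)c1)[C@H]3c1ccc(OC)cc1 | intermediate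
19 | trimethylsilyl dienol ether of the 1,6-adduct (enol ether at the enone carbonyl, tetrasubstituted C=C at the ring fusion) | C[Si](C)(C)OC1=CC2=C3[C@H](c4ccc(OC)cc4)c4c(OC)cc(OC)cc4[C@H]3[C@H](c3ccc(OC)cc3)[C@]23C(=O)[C@H]1[C@H](c1cc(OC)cc(OC)c1)[C@H]3c1ccc(OC)cc1 | intermediate
20 | hepta-O-methyl ether of the target | O=C1C=C2[C@H]3[C@H](c4ccc(OC)cc4)c4c(OC)cc(OC)cc4[C@H]3[C@H](c3ccc(OC)cc3)[C@]23C(=O)[C@H]1[C@H](c1cc(OC)cc(OC)c1)[C@H]3c1ccc(OC)cc1 | intermediate
21 | CNP0407321.1 | O=C1C=C2[C@H]3[C@H](c4ccc(O)cc4)c4c(O)cc(O)cc4[C@H]3[C@H](c3ccc(O)cc3)[C@]23C(=O)[C@H]1[C@H](c1cc(O)cc(O)c1)[C@H]3c1ccc(O)cc1 | target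

Total step count: 11. Longest linear sequence: 8 steps (10 to 21 through steps 4 to 11); the other branch (1 to 9) has 3 steps before the union.

Steps most likely to fail

Step 8. The indenide of 15 may add to the alkynamide of a second molecule of 15 faster than to the hindered arylidene ketone, so that self-condensation outruns the annulation. The indenide may also react through its other terminus, or the base may move the arylidene double bond into the ring. The fallback separates donor and acceptor and sets out from 13 and 9. Compound 13 is deprotonated with LiN(SiMe3)2 in THF at −78 °C; the 2-bromoindenide carries no acceptor and cannot self-condense, and it is added to 9 to give the Michael adduct, the bromoindenyl ketone F1. Sonogashira coupling of the vinyl bromide of F1 with 14 (Pd(PPh3)2Cl2, CuI, Et3N) gives the alkynamide ketone F2, the neutral form of 16. Cs2CO3 in DMSO then closes the spiro ring by intramolecular 5-exo-dig Michael addition, with wrong CH epimers returning through retro-Michael equilibration, and the route is rejoined at 17.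

Step 10. Conjugate addition to the donor-substituted dienone may be slow, may go 1,2 at the strained bridging ketone, or may be preceded by base-induced migration of the indene double bond, which would misdirect the aryl group. The fallback reverses the polarity and sets out from 18. Treated with anisole and catalytic TfOH in hexafluoroisopropanol at 0 °C, the protonated dienone is a cation at the indene CH that the ortho/para-dimethoxy ring stabilises. Anisole should attack it para, from the convex face (vinylogous Friedel–Crafts arylation), and tautomerisation gives 20 directly; no compound outside the list is made (F0).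

Step 9. The amide base may deprotonate the indene CH in competition with the ketone (followed by double-bond migration on quench), may strip formaldehyde from the N-methoxy group, or the hindered enolate may fail to reach the amide. The fallback is an aldol/oxidation sequence and sets out from 17. Soft enolisation with TBSOTf/Et3N gives the silyl enol ether F3. DIBAL-H at −78 °C reduces the Weinreb amide to the dienal F4. BF3·OEt2 at −78 °C effects an intramolecular Mukaiyama aldol addition to the bridged allylic alcohol F5. Dess–Martin periodinane then oxidises the carbinol, and the route is rejoined at 18.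

Further compounds
F1 | step 8 | (3R,4S)-2-[(2-bromo-4,6-dimethoxy-1H-inden-1-yl)(4-methoxyphenyl)methyl]-4-(3,5-dimethoxyphenyl)-3-(4-methoxyphenyl)cyclopentan-1-one (C2 epimers, new CH centres drawn as needed for ring closure) | O=C1C[C@H](c2cc(OC)cc(OC)c2)[C@@H](c2ccc(OC)cc2)C1[C@@H](c1ccc(OC)cc1)[C@@H]1c2cc(OC)cc(OC)c2C=C1Br
F2 | step 8 | alkynamide ketone: F1 with the bromine replaced by C≡C–C(=O)N(OMe)Me | O=C1C[C@H](c2cc(OC)cc(OC)c2)[C@@H](c2ccc(OC)cc2)C1[C@@H](c1ccc(OC)cc1)[C@@H]1c2cc(OC)cc(OC)c2C=C1C#CC(=O)N(C)OC
F0 | step 10 | none | none
F3 | step 9 | tert-butyldimethylsilyl enol ether of 17 (enol ether toward the CH2 of the cyclopentanone) | CON(C)C(=O)/C=C2/C3=Cc4c(OC)cc(OC)cc4[C@H]3[C@H](c3ccc(OC)cc3)[C@]23C(O[Si](C)(C)C(C)(C)C)=C[C@H](c2cc(OC)cc(OC)c2)[C@H]3c2ccc(OC)cc2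
F4 | step 9 | dienal: F3 with the Weinreb amide reduced to the aldehyde | O=C/C=C2/C3=Cc4c(OC)cc(OC)cc4[C@H]3[C@H](c3ccc(OC)cc3)[C@]23C(O[Si](C)(C)C(C)(C)C)=C[C@H](c2cc(OC)cc(OC)c2)[C@H]3c2ccc(OC)cc2
F5 | step 9 | bridged allylic alcohol: 18 with the enone carbonyl as CH(OH), carbinol epimers | OC1C=C2C3=Cc4c(OC)cc(OC)cc4[C@H]3[C@H](c3ccc(OC)cc3)[C@]23C(=O)[C@H]1[C@H](c1cc(OC)cc(OC)c1)[C@H]3c1ccc(OC)cc1
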